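Its constants stand for no real mixture; no experiment stands behind them.

The trap in this flask is a charge of J that looks ample, 0.300 M against 0.20 M of Z, which tempts me to plan longer runs. But each E costs two J: one arrives in Z.J and one in J.G.

Z 0.20 M; G 0.300 M; J 0.300 M; time 20 h

1. the state of affairs at 20 h: stopped, and by what, or still going (forward and back rates have come level / all of Z has reacted / it is still moving)
2. the E standing at 20 h, as a percentage of the Z charged
3. the Z.J standing at 20 h, as a percentage of the Z charged

- E is meant together with its D
- solid, in amounts per volume of the solution: D
- the reaction counts as stopped when no species that holds the Z changes by six tenths of a point or more over the second half of the time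
- run time (flask): 20 h

    Z + J → Z.J (k1 = 0.023 M⁻¹ s⁻¹)
    J + G → J.G (k2 = 0.0021 M⁻¹ s⁻¹)
    G → X (k3 = 1.1 × 10⁻⁴ s⁻¹)
    D ⇌ E, rate k4*(cs4 - [E]) while solid is left; crystals form when [E] > cs4 (cs4 = 0.074 M, k4 = 0.0069 s⁻¹)
    Z.J + J.G → E (k5 = 0.027 M⁻¹ s⁻¹)

The charges allow at most 75.0% of E, and that needs an even split of J. Z and G do not split it evenly. At the start, Z takes J 7.3 times as fast as G does, and the half-life of Z is 1.7 min.

So I give Z its full share first and call the remainder the surplus, s 0.100 M. The surplus yield is s over the Z charged, 50.0%.

| J | amount |
|---|---|
| charged | 0.300 M |
| taken by Z | 0.20 M |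
| s, left for G | 0.100 M |

J is the limiting reagent for E here. G is charged above s, though it also decays to X. Each J.G turns one Z.J into E, so the J that G catches early is not lost. The correction to the surplus yield is small: it subtracts free J left at the end and adds free Z left at the end. I set both aside and expect 50.0% of E and 50.0% of Z.J. My decision for the next run is more J, not more hours.

The forecast gives all of Z has reacted, 50.9% of E and 48.2% of Z.J: “G takes the remaining J”.

The flask gives all of Z has reacted, 49.8% of E and 50.1% of Z.J. In this flask the rate of J use by Z over that by G falls from 7.3 at the start to 0.18 at 1.52 h.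

In a neighbour flask charged with 0.75 M of J, the surplus yield is 275%, more than the Z can use, so I expect Z to cap E and no Z.J to stand. That flask gives 100% of E and 0% of Z.J.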